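## The problem

The target is a pentacyclic triterpenoid methyl ether in which cyclohexane rings A, B and C, a cycloheptanone ring D and a cyclohexane ring E are fused in a row. Serratane-type numbering is used: ring C is C8, C9, C11, C12, C14 and C27, and ring D is C12–C18. There are ten stereocentres (C3, C5, C8, C9, C10, C12, C14, C17, C18, C21). With β defined as the face of the C10 methyl group, MeO-3, H-5, Me-8, H-9, HO-14 and HO-21 are β and H-12, H-17 and Me-18 are α, so the A/B, B/C and D/E fusions are cis and the C/D fusion is trans. The cis fusions exclude the usual trans-selective tools (dissolving-metal reduction, undirected hydrogenation, polyene cyclisation); H-5 and H-17 must each be delivered to the face that already carries the angular methyl group. The quaternary carbons C10 and C18 must be set absolutely; from them C5, C17, C3 and C21 can be set by substrate control, C8 and C9 follow from the shape of the cis-decalin, C14 is fixed when ring C closes, and C12 is epimerisable next to the C13 ketone and may be left to equilibrate. Nearly every bond that could join the halves ends at a carbon next to a quaternary centre, so intermolecular SN2 reactions at C11 or C27 are not realistic. The C13 ketone and the tertiary C14 alcohol form an aldol array that will not survive strong base or acid (retro-aldol opening of ring D, dehydration to the C12=C14 enone), and the C3 methyl ether forbids late ether-cleaving Lewis acids. The enabling feature is quaternary C18, which lies between the C13 carbonyl of ring D and the ring-fusion carbon C17. The prochiral triketone 5 already holds ring D, both ring carbonyls and every ring E carbon except the C22 methyls, and its two ring carbonyls are enantiotopic, so one catalytic aldol closure of ring E (C17–C22) fixes C18. C10, C9 and C5 stand in the same relation, so the AB half can be drawn from the six-membered homologue 18.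

## Retrosynthesis

**39 from 38.** Only the O–benzyl bond at C21 is cut. A benzyl ether survives every reagent of the route and is removed by neutral hydrogenolysis, which leaves the C13/C14 aldol array alone; an ester or silyl ether would need base, acid or fluoride at the end.

**38 from 37 (C14–C27, ring C).** Ring C offers three closures: C8–C27 (no activating group on either carbon), C11–C12 (intramolecular enolate alkylation, which still needs the C14 carbinol made first) and C14–C27. The last creates the tertiary alcohol at the correct oxidation level as the ring closes. The precursor 37 is a seco compound with a 13,14-dione and a neopentyl iodide at C27. The forward samarium Barbier reaction must choose C14 over C13 and must place the oxygen axial on the new chair.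

**37 from 34 (C14 oxygen).** No skeletal bond is cut; the C14 carbonyl is traced back to the β-carbon of the C12=C14 enone 34 (conjugate borylation, oxidation, oxidation). Placing the oxygenation after the fragment union lets the enone itself serve as the coupling handle, and the enolisable dione never has to be C-alkylated.

**34 from 17 and 32 (C11–C12).** This cut divides the molecule into two bicyclic halves of similar size. Enolate alkylation with a C11 halide would be an SN2 reaction at a carbon flanked by two quaternary centres, and an aldol route would add redox steps. An sp3–sp2 Suzuki–Miyaura coupling of the α-iodoenone 17 with the alkylborane from alkene 32 has neither problem. The forward hydroboration must also set C9.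

**17 from 16, 14 and 13 (ring D handle and the D/E fusion).** The iodoenone comes from enone 16, which comes from the cis-fused alcohol 14 by oxidation and dehydrogenation; only C12 carries α-hydrogens. The C17–H bond is traced to hydrogenation of the C16=C17 alkene 13, directed by the 13-hydroxyl, which is cis to the C18 methyl.

**13 from 7 (C22 methyls, C21 carbinol).** Both C22–CH3 bonds are cut back to the enone of 7 (deconjugative double methylation of 9 to 10, two equivalents of iodomethane 2). The C21 carbinol (11) comes from the ketone by equatorial hydride attack; the 13-hydroxyl (8) comes from borohydride reduction of the saturated ketone of 7.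

**7 from 5 (C17–C22, ring E; the key cut).** The alternative is to cut ring D, which leaves the quaternary C18 unsolved. Cutting C17–C22 gives the achiral triketone 5 and asks only that a chiral amine distinguish two enantiotopic carbonyls.

**5 from 3 and 4; 3 from 1 and 2.** The C18–C19 bond is a Michael addition to but-3-en-2-one 4 and the C18–CH3 bond a C-methylation of cycloheptane-1,3-dione 1.

**32 from 31, 28 and 26 (C11, C27, C8).** C11 is a methylene installed on the non-enolisable C9 ketone 31. The C27 iodide is traced through alcohol 29 to the benzyloxymethyl ketone 28. Quaternary C8 is cut at both exocyclic bonds: benzyloxymethylation (27), then methylation on the convex face of the cis-decalone enolate.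

**26 from 24, 21 and 18 (rings A/B).** The cis-decalone 26 comes from 18 by the same operations as the DE half: borohydride, silylation, double methylation (21), reduction and O-methylation (22, 23), desilylation (24), hydroxyl-directed hydrogenation (25), oxidation. The 3β-oxygen is cis to the angular methyl here and is made with a small hydride.

## Roads not taken

**Alternative 1:** Ring D is cut at C15–C16 and closed last by ring-closing metathesis. The diene A1 carries one vinyl group on the tertiary carbinol C14 and one on C17; a ruthenium alkylidene catalyst of the second-generation Grubbs type would close the cycloheptene A2, and hydrogenation and desilylation would finish. Merits: seven-membered ring-closing metathesis is dependable, the C14 carbinol would come from a simple vinyl addition to a ketone, and no seven-membered amine-catalysed aldol of uncertain selectivity is needed. In these respects it is better than the chosen plan, which spends three steps on the C14 oxygen. Weak points: A1 needs a ketone link C12–C13–C18 between a tricyclic ABC unit and ring E, made by acylation next to quaternary C18. One vinyl group sits on a fully substituted carbinol carbon and the other between two quaternary carbons, so catalyst loading onto either alkene is slow. C17 and C18 of ring E must be solved separately. Against this the chosen plan sets C18 catalytically in its third step and takes the hindered C13 ketone from a commercial ring.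

**Alternative 2:** Ring E is built alone: C16–C17 and C18–CH3 are cut. A vinylcopper reagent would add to C17 of the enoate A3 and the ester enolate would be methylated in the same flask to give A4. Merits: the methyl group enters anti to the new vinyl group, which gives the cis H-17/Me-18 relation directly. This is more certain than the directed hydrogenation of the chosen plan. Weak points: the β-carbon of A3 is next to the C22 quaternary carbon and is a poor acceptor; the absolute configuration is not addressed without an auxiliary or a chiral ligand; and A4 is only ring E, so ring D must still be closed (for example through A1), which adds many steps. The chosen plan obtains rings D and E with C18 set in three steps from achiral materials.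

Key step: step 3

Assumption: the ring fusions are taken as the stereodescriptors of the target define them (A/B, B/C and D/E cis, C/D trans; β: MeO-3, H-5, Me-8, H-9, Me-10, HO-14, HO-21; α: H-12, H-17, Me-18).

## Route

Step 1
Reactants: 1 cycloheptane-1,3-dione; 2 iodomethane
Product: 3 2-methylcycloheptane-1,3-dione
Conditions: MeI, KOH, H2O–MeOH, 60 °C
Reagents that add atoms: none
Why: C-alkylation of the 1,3-dione enolate; the protic medium solvates the enolate oxygens and steers iodomethane to carbon.

Step 2
Reactants: 3 2-methylcycloheptane-1,3-dione; 4 but-3-en-2-one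
Product: 5 2-methyl-2-(3-oxobutyl)cycloheptane-1,3-dione
Conditions: Et3N (10 mol %), EtOAc, 23 °C
Reagents that add atoms: none
Why: Michael addition of the tertiary dione carbon to the enone; C18 becomes quaternary but not yet stereogenic because the two ring carbonyls remain mirror-related.

Step 3
Reactants: 5 2-methyl-2-(3-oxobutyl)cycloheptane-1,3-dione
Product: 7 (S)-ring-DE enedione, via cis-fused ketol 6 (not isolated)
Conditions: N-tosyl-(Sa)-binam-L-prolinamide (5 mol %), PhCO2H (2.5 mol %), neat, 22 °C
Reagents that add atoms: none
Why: The pyrrolidine nitrogen condenses with the side-chain methyl ketone to the enamine C21=C22, and C22 adds to one ring carbonyl (C17) through a chair-like transition state in which the amide and sulfonamide N–H groups hydrogen-bond to that carbonyl; hydrolysis gives ketol 6, which loses water under the benzoic acid co-catalyst to enone 7. This is the Hajos–Parrish–Eder–Sauer–Wiechert aldol cyclisation, a reaction class established for 2-alkyl-2-(3-oxobutyl)cycloalkane-1,3-diones, of which the cycloheptanedione is the next ring homologue. Ring E closes by a 6-(enolendo)-exo-trig aldol addition. The only lasting stereocentre, quaternary C18, is set by the choice between the enantiotopic carbonyls C13 and C17, controlled by the L-pyrrolidine and the (Sa)-binaphthyl hydrogen-bond donors; the L series gives the (S) enedione with the six-membered dione and the same sense is expected here. The step needs enantiotopic-group selectivity only, since the methyl ketone is the sole unhindered enamine site and the mirror plane of 5 makes both ring carbonyls otherwise identical; the untouched carbonyl becomes the C13 ketone.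

Step 4
Reactants: 7 (S)-ring-DE enedione
Product: 8 13-hydroxy enone
Conditions: NaBH4 (0.3 equiv), EtOH, −15 °C
Reagents that add atoms: none
Why: Chemoselective borohydride reduction of the saturated C13 ketone in the presence of the less electrophilic conjugated C21 carbonyl; hydride enters anti to the neighbouring angular methyl, so the 13-hydroxyl is cis to it, as with the six-membered homologue.

Step 5
Reactants: 8 13-hydroxy enone
Product: 9 13-O-TBS enone
Conditions: TBSCl, imidazole, DMF, 40 °C
Reagents that add atoms: tert-butyldimethylsilyl chloride, CC(C)(C)[Si](C)(C)Cl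
Why: Silyl ether formation; the ether keeps the alkoxide from being O-methylated in the next step.

Step 6
Reactants: 9 13-O-TBS enone; 2 iodomethane (first methyl group)
Product: 10 13-O-TBS 22,22-dimethyl-Δ16-21-ketone
Conditions: KOt-Bu (3 equiv), MeI (6 equiv), t-BuOH–THF, 0 → 23 °C
Reagents that add atoms: iodomethane (second methyl group), CI
Why: Deconjugative double α-alkylation of the enone: the extended dienolate (γ-deprotonation at C16) is methylated at C22, the monomethyl ketone is deprotonated again and takes a second molecule of iodomethane at the same carbon, which moves the double bond to C16=C17.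

Step 7
Reactants: 10 13-O-TBS 22,22-dimethyl-Δ16-21-ketone
Product: 11 13-O-TBS Δ16-21-ol
Conditions: Li(s-Bu)3BH, THF, −78 °C
Reagents that add atoms: none
Why: Ketone reduction by a bulky trialkylborohydride: equatorial attack on the C21 carbonyl gives the axial alcohol, trans to the C18 methyl, the outcome known for 4,4-dimethyl-3-keto terpenoids.

Step 8
Reactants: 11 13-O-TBS Δ16-21-ol
Product: 12 21-O-benzyl 13-O-TBS diether
Conditions: NaH, BnBr, Bu4NI (cat.), DMF, 0 → 40 °C
Reagents that add atoms: benzyl bromide, BrCc1ccccc1
Why: Williamson etherification of the hindered secondary alkoxide; the silyl ether is stable to sodium hydride.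

Step 9
Reactants: 12 21-O-benzyl 13-O-TBS diether
Product: 13 21-O-benzyl Δ16-13-ol
Conditions: Bu4NF, THF, 50 °C
Reagents that add atoms: none
Why: Fluoride cleavage of the silyl ether frees the hydroxyl that directs the next step.

Step 10
Reactants: 13 21-O-benzyl Δ16-13-ol
Product: 14 21-O-benzyl cis-fused 13-ol
Conditions: [Ir(cod)(PCy3)(py)]PF6 (10 mol %), H2 (1 atm), CH2Cl2, 23 °C
Reagents that add atoms: none
Why: Hydroxyl-directed homogeneous hydrogenation of a cyclic homoallylic alcohol: the cationic iridium centre binds the 13-hydroxyl and delivers hydrogen to the same face of C16=C17, so H-17 ends cis to the C18 methyl; the benzyl ether oxygen binds far more weakly.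

Step 11
Reactants: 14 21-O-benzyl cis-fused 13-ol
Product: 16 cis-fused Δ12(14)-13-enone, via cis-fused 13-ketone 15 (not isolated)
Conditions: IBX (4 equiv), 4-methoxypyridine N-oxide (4 equiv), DMSO, 23 °C
Reagents that add atoms: none
Why: IBX oxidises the alcohol to ketone 15 and, as its N-oxide complex, dehydrogenates it at room temperature through the enol; C12 is the only α-carbon with hydrogens (C18 is quaternary), so only the C12=C14 enone can form.

Step 12
Reactants: 16 cis-fused Δ12(14)-13-enone
Product: 17 12-iodo-Δ12(14)-13-enone
Conditions: I2, pyridine, CH2Cl2, 0 → 23 °C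
Reagents that add atoms: iodine, II
Why: α-Iodination of a cyclic enone by pyridine conjugate addition, iodination of the enolate and elimination (Baylis–Hillman-type sequence).

Step 13
Reactants: 18 (S)-Wieland–Miescher ketone
Product: 19 9-hydroxy enone
Conditions: NaBH4 (0.3 equiv), EtOH, −10 °C
Reagents that add atoms: none
Why: Chemoselective reduction of the saturated C9 ketone; hydride enters anti to the angular methyl and the 9-hydroxyl is cis to it.

Step 14
Reactants: 19 9-hydroxy enone
Product: 20 9-O-TBS enone
Conditions: TBSCl, imidazole, DMF, 23 °C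
Reagents that add atoms: tert-butyldimethylsilyl chloride, CC(C)(C)[Si](C)(C)Cl
Why: Silyl ether formation, for the same reason as in step 5.

Step 15
Reactants: 20 9-O-TBS enone; 2 iodomethane (first methyl group)
Product: 21 9-O-TBS 4,4-dimethyl-Δ5-3-ketone
Conditions: KOt-Bu (3 equiv), MeI (6 equiv), t-BuOH–THF, 0 → 23 °C
Reagents that add atoms: iodomethane (second methyl group), CI
Why: Deconjugative double α-methylation of the enone through its dienolate; two successive alkylations with iodomethane place both methyls on C4 and the double bond at C5=C6.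

Step 16
Reactants: 21 9-O-TBS 4,4-dimethyl-Δ5-3-ketone
Product: 22 9-O-TBS Δ5-3β-ol
Conditions: NaBH4, MeOH, 0 °C
Reagents that add atoms: none
Why: Axial attack of the small hydride on the 4,4-dimethyl-3-ketone gives the equatorial 3β-alcohol, cis to the C10 methyl.

Step 17
Reactants: 22 9-O-TBS Δ5-3β-ol; 2 iodomethane
Product: 23 9-O-TBS 3β-methoxy-Δ5-octalin
Conditions: NaH, MeI, THF, 0 → 45 °C
Reagents that add atoms: none
Why: Williamson O-methylation installs the permanent C3 methyl ether.

Step 18
Reactants: 23 9-O-TBS 3β-methoxy-Δ5-octalin
Product: 24 3β-methoxy-Δ5-9-ol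
Conditions: Bu4NF, THF, 50 °C
Reagents that add atoms: none
Why: Fluoride desilylation frees the directing 9-hydroxyl.

Step 19
Reactants: 24 3β-methoxy-Δ5-9-ol
Product: 25 3β-methoxy cis-decalin-9-ol
Conditions: [Ir(cod)(PCy3)(py)]PF6 (10 mol %), H2 (1 atm), CH2Cl2, 23 °C
Reagents that add atoms: none
Why: Hydroxyl-directed hydrogenation of a cyclohex-3-en-1-ol: the 9β-hydroxyl delivers hydrogen to the β face of C5=C6, so H-5 is cis to the C10 methyl and the decalin is cis-fused.

Step 20
Reactants: 25 3β-methoxy cis-decalin-9-ol
Product: 26 3β-methoxy cis-decalin-9-one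
Conditions: Dess–Martin periodinane, CH2Cl2, 23 °C
Reagents that add atoms: none
Why: Alcohol oxidation; C5 cannot epimerise because quaternary C10 separates it from the ketone.

Step 21
Reactants: 26 3β-methoxy cis-decalin-9-one
Product: 27 8-(benzyloxymethyl) 9-ketone
Conditions: LiN(i-Pr)2, THF, −78 °C; BnOCH2Cl, −78 → −20 °C
Reagents that add atoms: benzyl chloromethyl ether, ClCOCc1ccccc1
Why: Alkylation of the lithium enolate, which can form only towards C8; the C8 configuration does not matter here because it is erased in step 22.

Step 22
Reactants: 27 8-(benzyloxymethyl) 9-ketone; 2 iodomethane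
Product: 28 8α-(benzyloxymethyl)-8β-methyl 9-ketone
Conditions: KN(SiMe3)2, THF, −78 °C; MeI, −78 → −40 °C
Reagents that add atoms: none
Why: Enolate alkylation that creates quaternary C8: the cis-decalin enolate is attacked on its convex β face, anti to the axial C1 methylene that shields the α face, so the methyl enters cis to the C10 methyl; low temperature suppresses β-elimination of benzyloxide.

Step 23
Reactants: 28 8α-(benzyloxymethyl)-8β-methyl 9-ketone
Product: 29 8α-(hydroxymethyl)-8β-methyl 9-ketone
Conditions: H2 (1 atm), Pd/C, EtOAc, 23 °C
Reagents that add atoms: none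
Why: Hydrogenolysis of the benzyl ether under neutral conditions, which avoids retro-aldol loss of formaldehyde.

Step 24
Reactants: 29 8α-(hydroxymethyl)-8β-methyl 9-ketone
Product: 31 8α-(iodomethyl)-8β-methyl 9-ketone, via C27 triflate 30 (not isolated)
Conditions: Tf2O, pyridine, CH2Cl2, −78 → 0 °C; then NaI, DMF, 40 °C
Reagents that add atoms: trifluoromethanesulfonic anhydride, O=S(=O)(OS(=O)(=O)C(F)(F)F)C(F)(F)F (retained only in 30); sodium iodide, [Na+].[I-]
Why: Sulfonylation and SN2 displacement; the triflate is needed for substitution at the neopentyl carbon, and the ketone has no α-hydrogen, so neither elimination nor cyclopropane formation can compete.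

Step 25
Reactants: 31 8α-(iodomethyl)-8β-methyl 9-ketone
Product: 32 AB alkene
Conditions: Cp2TiMe2, toluene, 70 °C
Reagents that add atoms: bis(cyclopentadienyl)dimethyltitanium Cp2TiMe2, [CH3-].[CH3-].[Ti+4].c1cc[cH-]c1.c1cc[cH-]c1
Why: Petasis methylenation; the titanium methylidene Cp2Ti=CH2 adds to hindered, non-enolisable ketones that resist phosphorus ylides and leaves the alkyl iodide alone.

Step 26
Reactants: 32 AB alkene; 17 12-iodo-Δ12(14)-13-enone
Product: 34 coupled 12-alkyl-Δ12(14)-13-enone, via B-alkyl-9-BBN 33 (not isolated)
Conditions: 9-BBN, THF, 65 °C; then 17, Pd(dppf)Cl2 (5 mol %), AsPh3 (10 mol %), Cs2CO3, DMF–THF–H2O, 23 °C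
Reagents that add atoms: 9-borabicyclo[3.3.1]nonane, [BH]1C2CCCC1CCC2 (retained only in 33)
Why: Hydroboration followed by B-alkyl Suzuki–Miyaura coupling with an α-iodoenone. Boron adds to the terminal C11 and hydrogen to C9 from the convex β face (the α face is flanked by the axial C1 and C27 methylenes), which sets H-9 cis to both methyls. Zerovalent palladium inserts into the vinyl C–I bond far faster than into the neopentyl C–I bond.

Step 27
Reactants: 34 coupled 12-alkyl-Δ12(14)-13-enone
Product: 36 14-hydroxy 13-ketone, via 14-pinacolboronate 35 (not isolated)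
Conditions: CuCl (5 mol %), Xantphos (5 mol %), NaOt-Bu (10 mol %), B2pin2 (1.1 equiv), MeOH (2 equiv), THF, 23 °C; then NaBO3·4H2O, THF–H2O, 23 °C
Reagents that add atoms: bis(pinacolato)diboron, CC1(C)OB(OC1(C)C)B1OC(C)(C)C(C)(C)O1 (retained only in 35); sodium perborate, [Na+].[Na+].O[B-]1(O)OO[B-](O)(O)OO1
Why: Copper-catalysed conjugate borylation (the boryl-copper species adds to C14, methanol protonates the enolate) and perborate oxidation of the C–B bond; the new centres at C12 and C14 are erased or reset later. Catalytic alkoxide and limiting diboron keep the neopentyl iodide untouched.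

Step 28
Reactants: 36 14-hydroxy 13-ketone
Product: 37 13,14-dione
Conditions: Dess–Martin periodinane, CH2Cl2, 23 °C
Reagents that add atoms: none
Why: Oxidation of a β-hydroxy ketone to the 1,3-diketone, for which this reagent is the standard choice; seven-membered 1,3-diones stay largely in the diketo form.

Step 29
Reactants: 37 13,14-dione
Product: 38 21-O-benzyl ether of the target
Conditions: SmI2 (2.5 equiv), NiI2 (1 mol %), THF, −78 → 0 °C; aq. NH4Cl
Reagents that add atoms: none
Why: Samarium diiodide intramolecular Barbier reaction of an ω-iodoalkyl β-dicarbonyl compound (6-exo-trig closure of ring C): C27 adds to the C14 carbonyl, not to C13, which is shielded by quaternary C18. In the only chair available to ring C on the cis-fused AB unit, the ring D carbons C13 and C15 are both equatorial, so the oxygen is axial (14β-OH, trans C/D). The metal bridging both carbonyl oxygens favours the same hydroxyl/acyl cis relation, and C12 settles as the equatorial-acyl epimer (H-12 α) by enolisation.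

Step 30
Reactants: 38 21-O-benzyl ether of the target
Product: 39 CNP0259231.1
Conditions: H2 (1 atm), Pd(OH)2/C, EtOAc–MeOH, 23 °C
Reagents that add atoms: none
Why: Neutral hydrogenolysis of the benzyl ether; the hindered ketone, the tertiary alcohol and the methyl ether are inert, and no base or acid touches the aldol array.

## Compound list

1 | cycloheptane-1,3-dione | O=C1CCCCC(=O)C1 | starting material
2 | iodomethane | CI | starting material
3 | 2-methylcycloheptane-1,3-dione | CC1C(=O)CCCCC1=O | intermediate
4 | but-3-en-2-one | CC(=O)C=C | starting material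
5 | 2-methyl-2-(3-oxobutyl)cycloheptane-1,3-dione | CC(=O)CCC1(C)C(=O)CCCCC1=O | intermediate
6 | cis-fused ketol (17-hydroxy-13,21-dione, 17-OH cis to the C18 methyl) | C[C@]12CCC(=O)C[C@@]1(O)CCCCC2=O | intermediate (not isolated)
7 | (S)-ring-DE enedione (cycloheptanone 13-ketone fused to cyclohexenone, 21-ketone, C17=C22, C18 methyl) | C[C@]12CCC(=O)C=C1CCCCC2=O | intermediate
8 | 13-hydroxy enone (13-OH cis to the C18 methyl) | C[C@]12CCC(=O)C=C1CCCC[C@@H]2O | intermediate
9 | 13-O-TBS enone | C[C@]12CCC(=O)C=C1CCCC[C@@H]2O[Si](C)(C)C(C)(C)C | intermediate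
10 | 13-O-TBS 22,22-dimethyl-Δ16-21-ketone | C[C@]12CCC(=O)C(C)(C)C1=CCCC[C@@H]2O[Si](C)(C)C(C)(C)C | intermediate
11 | 13-O-TBS Δ16-21-ol (21-OH trans to the C18 methyl) | C[C@]12CC[C@@H](O)C(C)(C)C1=CCCC[C@@H]2O[Si](C)(C)C(C)(C)C | intermediate
12 | 21-O-benzyl 13-O-TBS diether | C[C@]12CC[C@@H](OCc3ccccc3)C(C)(C)C1=CCCC[C@@H]2O[Si](C)(C)C(C)(C)C | intermediate
13 | 21-O-benzyl Δ16-13-ol | C[C@]12CC[C@@H](OCc3ccccc3)C(C)(C)C1=CCCC[C@@H]2O | intermediate
14 | 21-O-benzyl cis-fused 13-ol (H-17 cis to the C18 methyl) | C[C@]12CC[C@@H](OCc3ccccc3)C(C)(C)[C@H]1CCCC[C@@H]2O | intermediate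
15 | 21-O-benzyl cis-fused 13-ketone | C[C@]12CC[C@@H](OCc3ccccc3)C(C)(C)[C@H]1CCCCC2=O | intermediate (not isolated)
16 | 21-O-benzyl cis-fused Δ12(14)-13-enone | C[C@]12CC[C@@H](OCc3ccccc3)C(C)(C)[C@H]1CCC=CC2=O | intermediate
17 | 21-O-benzyl 12-iodo-Δ12(14)-13-enone | C[C@]12CC[C@@H](OCc3ccccc3)C(C)(C)[C@H]1CCC=C(I)C2=O | intermediate
18 | (S)-Wieland–Miescher ketone | C[C@]12CCC(=O)C=C1CCCC2=O | starting material
19 | 9-hydroxy enone (9-OH cis to the C10 methyl) | C[C@]12CCC(=O)C=C1CCC[C@@H]2O | intermediate
20 | 9-O-TBS enone | C[C@]12CCC(=O)C=C1CCC[C@@H]2O[Si](C)(C)C(C)(C)C | intermediate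
21 | 9-O-TBS 4,4-dimethyl-Δ5-3-ketone | C[C@]12CCC(=O)C(C)(C)C1=CCC[C@@H]2O[Si](C)(C)C(C)(C)C | intermediate
22 | 9-O-TBS 4,4-dimethyl-Δ5-3β-ol | C[C@]12CC[C@H](O)C(C)(C)C1=CCC[C@@H]2O[Si](C)(C)C(C)(C)C | intermediate
23 | 9-O-TBS 3β-methoxy-4,4-dimethyl-Δ5-octalin | C[C@]12CC[C@H](OC)C(C)(C)C1=CCC[C@@H]2O[Si](C)(C)C(C)(C)C | intermediate
24 | 3β-methoxy-Δ5-9-ol | C[C@]12CC[C@H](OC)C(C)(C)C1=CCC[C@@H]2O | intermediate
25 | 3β-methoxy cis-decalin-9-ol (H-5 cis to the C10 methyl) | C[C@]12CC[C@H](OC)C(C)(C)[C@H]1CCC[C@@H]2O | intermediate
26 | 3β-methoxy cis-decalin-9-one | C[C@]12CC[C@H](OC)C(C)(C)[C@H]1CCCC2=O | intermediate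
27 | 8-(benzyloxymethyl) 9-ketone (C8 epimers) | C[C@]12CC[C@H](OC)C(C)(C)[C@H]1CCC(COCc3ccccc3)C2=O | intermediate
28 | 8α-(benzyloxymethyl)-8β-methyl 9-ketone | C[C@]12CC[C@H](OC)C(C)(C)[C@H]1CC[C@@](C)(COCc3ccccc3)C2=O | intermediate
29 | 8α-(hydroxymethyl)-8β-methyl 9-ketone | C[C@]12CC[C@H](OC)C(C)(C)[C@H]1CC[C@@](C)(CO)C2=O | intermediate
30 | C27 triflate | C[C@]12CC[C@H](OC)C(C)(C)[C@H]1CC[C@@](C)(COS(=O)(=O)C(F)(F)F)C2=O | intermediate (not isolated)
31 | 8α-(iodomethyl)-8β-methyl 9-ketone | C[C@]12CC[C@H](OC)C(C)(C)[C@H]1CC[C@@](C)(CI)C2=O | intermediate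
32 | AB alkene (9-methylene-8α-(iodomethyl) cis-decalin) | C[C@]12CC[C@H](OC)C(C)(C)[C@H]1CC[C@@](C)(CI)C2=C | intermediate
33 | B-(C11-alkyl)-9-BBN (H-9 β) | C[C@]12CC[C@H](OC)C(C)(C)[C@H]1CC[C@@](C)(CI)[C@H]2CB3C4CCCC3CCC4 | intermediate (not isolated)
34 | coupled 12-alkyl-Δ12(14)-13-enone (rings A, B, D, E) | C[C@]12CC[C@H](OC)C(C)(C)[C@H]1CC[C@@](C)(CI)[C@H]2CC3=CCC[C@@H]4C(C)(C)[C@H](OCc5ccccc5)CC[C@]4(C)C3=O | intermediate
35 | 14-pinacolboronate 13-ketone (C12 and C14 epimers) | C[C@]12CC[C@H](OC)C(C)(C)[C@H]1CC[C@@](C)(CI)[C@H]2CC3C(B5OC(C)(C)C(C)(C)O5)CC[C@@H]4C(C)(C)[C@H](OCc5ccccc5)CC[C@]4(C)C3=O | intermediate (not isolated)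
36 | 14-hydroxy 13-ketone (C12 and C14 epimers) | C[C@]12CC[C@H](OC)C(C)(C)[C@H]1CC[C@@](C)(CI)[C@H]2CC3C(O)CC[C@@H]4C(C)(C)[C@H](OCc5ccccc5)CC[C@]4(C)C3=O | intermediate
37 | 13,14-dione with C27 iodide (C12 configurationally labile) | C[C@]12CC[C@H](OC)C(C)(C)[C@H]1CC[C@@](C)(CI)[C@H]2CC3C(=O)CC[C@@H]4C(C)(C)[C@H](OCc5ccccc5)CC[C@]4(C)C3=O | intermediate
38 | 21-O-benzyl ether of the target | CO[C@H]1CC[C@@]2(C)[C@H](CC[C@@]3(C)C[C@@]4(O)CC[C@@H]5C(C)(C)[C@H](OCc6ccccc6)CC[C@]5(C)C(=O)[C@@H]4C[C@H]32)C1(C)C | intermediate
39 | CNP0259231.1 | CO[C@H]1CC[C@@]2(C)[C@H](CC[C@@]3(C)C[C@@]4(O)CC[C@@H]5C(C)(C)[C@H](O)CC[C@]5(C)C(=O)[C@@H]4C[C@H]32)C1(C)C | target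

## Step count and risks

Total: 30 steps. Longest linear sequence: 18 steps (18 to 39, steps 13–30). The DE branch (1 to 17) is 12 steps before the union.

**Step 3 (key step).** The likely failure is weak discrimination between the two enantiotopic ring carbonyls: the seven-membered dione is more flexible than its five- and six-membered relatives, so the hydrogen-bonded transition states may differ less, and dehydration of the ketol may also stall. Fallback from 5: cyclise with pyrrolidinium acetate to the racemic ring-DE enedione F1 and resolve it by enantioselective biocatalytic carbonyl reduction (a ketoreductase, or the yeast reduction used as a kinetic resolution for the six-membered homologue). Only the (S)-enantiomer is reduced, giving 8, where the route is rejoined.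

**Step 10 (and its twin, step 19, the easier six-membered case).** Facial selectivity may be poor if the hydroxyl does not hold the metal over the methyl-bearing face of the flexible seven-membered ring, and the hindered trisubstituted alkene may turn over slowly enough for the catalyst to deactivate. Fallback from 9: hydrogenate the conjugated enone over Pd/C, which favours cis fusion for angularly methylated bicyclic enones, to the cis-fused 13-O-TBS 21-ketone F2. Methylate twice at C22 with KOt-Bu and MeI (cis-fused ketones enolise towards the ring-fusion side) to the cis-fused 13-O-TBS 22,22-dimethyl-21-ketone F3. Reduce with Li(s-Bu)3BH to the cis-fused 13-O-TBS 21-ol F4, benzylate to the cis-fused 21-O-benzyl 13-O-TBS diether F5, and desilylate with Bu4NF to rejoin at 14.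

**Step 22.** The methyl group may enter on the α face if the enolate reacts through a conformer in which ring A does not shield that face, giving the wrong C8 epimer. Fallback from 26: reverse the order of the two alkylations. Methylate first to the 8-methyl cis-decalin-9-one F6, then alkylate its enolate with benzyl chloromethyl ether, so that the C27 unit is delivered to the face the second electrophile prefers. The route is rejoined at 28.

**Step 26.** Hydroboration of an alkene flanked by two quaternary carbons may be slow or may deliver hydrogen to the wrong face of C9, and insertion of palladium into the neopentyl C–I bond or slow transmetallation of the β-branched alkylborane could erode the coupling. Fallback from 33 and 16: oxidise 33 with NaBO3 to the AB C11 primary alcohol F7 and with Dess–Martin periodinane to the AB C11 aldehyde F8. In parallel, epoxidise 16 (H2O2, NaOH) to the 12,14-epoxy 13-ketone F9 and isomerise it with Pd(PPh3)4 and dppe to the ring-DE 13,14-dione F10. Join F8 and F10 by proline-catalysed Knoevenagel condensation with in-situ Hantzsch ester reduction, which gives 37 directly.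

**Step 29.** The enolisable dione may be deprotonated or simply reduced instead of cyclising, and some attack at C13 cannot be excluded. Fallback from 36: never form the dione, and close ring C on a simple ketone.
- Reduce the C13 ketone with NaBH4 to the seco 13,14-diol F11.
- Oxidise only the C14 carbinol with TEMPO and PhI(OAc)2 to the 13-hydroxy 14-ketone F12. Oxoammonium oxidants are slow at a carbinol such as C13, which is flanked by quaternary C18 and branched C12.
- Close ring C with SmI2 to the pentacyclic 13,14-diol 21-benzyl ether F13.
- Oxidise the secondary C13 alcohol with Dess–Martin periodinane (the tertiary 14-hydroxyl is inert and C12 then equilibrates), which rejoins the route at 38.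

## Further compounds

F1 | step 3 | racemic ring-DE enedione | CC12CCC(=O)C=C1CCCCC2=O
F2 | step 10 | cis-fused 13-O-TBS 21-ketone (H-17 cis to the C18 methyl) | C[C@]12CCC(=O)C[C@H]1CCCC[C@@H]2O[Si](C)(C)C(C)(C)C
F3 | step 10 | cis-fused 13-O-TBS 22,22-dimethyl-21-ketone | C[C@]12CCC(=O)C(C)(C)[C@H]1CCCC[C@@H]2O[Si](C)(C)C(C)(C)C
F4 | step 10 | cis-fused 13-O-TBS 21-ol (21-OH trans to the C18 methyl) | C[C@]12CC[C@@H](O)C(C)(C)[C@H]1CCCC[C@@H]2O[Si](C)(C)C(C)(C)C
F5 | step 10 | cis-fused 21-O-benzyl 13-O-TBS diether | C[C@]12CC[C@@H](OCc3ccccc3)C(C)(C)[C@H]1CCCC[C@@H]2O[Si](C)(C)C(C)(C)C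
F6 | step 22 | 8-methyl cis-decalin-9-one (C8 epimers) | C[C@]12CC[C@H](OC)C(C)(C)[C@H]1CCC(C)C2=O
F7 | step 26 | AB C11 primary alcohol | C[C@]12CC[C@H](OC)C(C)(C)[C@H]1CC[C@@](C)(CI)[C@H]2CO
F8 | step 26 | AB C11 aldehyde | C[C@]12CC[C@H](OC)C(C)(C)[C@H]1CC[C@@](C)(CI)[C@H]2C=O
F9 | step 26 | 12,14-epoxy 13-ketone | C[C@]12CC[C@@H](OCc3ccccc3)C(C)(C)[C@H]1CCC3OC3C2=O
F10 | step 26 | ring-DE 13,14-dione | C[C@]12CC[C@@H](OCc3ccccc3)C(C)(C)[C@H]1CCC(=O)CC2=O
F11 | step 29 | seco 13,14-diol with C27 iodide (C12, C13 and C14 epimers) | C[C@]12CC[C@H](OC)C(C)(C)[C@H]1CC[C@@](C)(CI)[C@H]2CC3C(O)CC[C@@H]4C(C)(C)[C@H](OCc5ccccc5)CC[C@]4(C)C3O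
F12 | step 29 | 13-hydroxy 14-ketone (C12 and C13 epimers) | C[C@]12CC[C@H](OC)C(C)(C)[C@H]1CC[C@@](C)(CI)[C@H]2CC3C(=O)CC[C@@H]4C(C)(C)[C@H](OCc5ccccc5)CC[C@]4(C)C3O
F13 | step 29 | pentacyclic 13,14-diol 21-benzyl ether (C12 and C13 epimers) | CO[C@H]1CC[C@@]2(C)[C@H](CC[C@@]3(C)C[C@@]4(O)CC[C@@H]5C(C)(C)[C@H](OCc6ccccc6)CC[C@]5(C)C(O)C4C[C@H]32)C1(C)C
A1 | alternative 1 | C14,C17-divinyl seco-ring-D ketone, 21-O-TBS | CO[C@H]1CC[C@@]2(C)[C@H](CC[C@@]3(C)C[C@@](O)(C=C)[C@@H](C[C@H]32)C(=O)[C@@]4(C)CC[C@@H](O[Si](C)(C)C(C)(C)C)C(C)(C)[C@H]4C=C)C1(C)C
A2 | alternative 1 | 15,16-dehydro target 21-O-TBS ether | CO[C@H]1CC[C@@]2(C)[C@H](CC[C@@]3(C)C[C@@]4(O)/C=C\[C@@H]5C(C)(C)[C@H](O[Si](C)(C)C(C)(C)C)CC[C@]5(C)C(=O)[C@@H]4C[C@H]32)C1(C)C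
A3 | alternative 2 | methyl 4,4-ethylenedioxy-3,3-dimethylcyclohex-1-ene-1-carboxylate | COC(=O)C1=CC(C)(C)C2(OCCO2)CC1
A4 | alternative 2 | ring E ester with C17 vinyl and C18 methyl | COC(=O)[C@@]1(C)CCC2(OCCO2)C(C)(C)[C@H]1C=C
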